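**The constants.** I had no rate constants for this flask, so I drew an estimate from the epsilon run, which looks nearly the same: E is charged alike, but D stands at 31 mM there against 22.0 mM here. In epsilon, E already read 0% at 2.00 h, with a scatter of 0.5 percentage points.

the same everywhere: E 20 mM

| flask | D | remark | time |
|---|---|---|---|
| epsilon | 31 mM | run made earlier |  |
| gamma | 48 mM | run made earlier |  |
| flask | 22.0 mM |  | 8.0 h |

| run | time / h | E / % | Z / % | L / % |
|---|---|---|---|---|
| epsilon | 2.00 | 0 | 3.0 | 66.1 |
| epsilon | 4.00 | 0 | 2.8 | 66.9 |
| epsilon | 6.00 | 0 | 2.8 | 67.1 |
| epsilon | 8.00 | 0.2 | 2.1 | 66.6 |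
| epsilon | 10.0 | 0 | 2.4 | 67.1 |
| gamma | 2.00 | 0 | 2.3 | 74.0 |
| gamma | 4.00 | 0.4 | 2.2 | 73.4 |
| gamma | 6.00 | 0 | 3.1 | 73.0 |
| gamma | 8.00 | 0.2 | 3.0 | 73.6 |
| gamma | 10.0 | 0.9 | 2.2 | 73.6 |

(each reading ± 0.5 percentage points)

1. at 8.0 h, what has stopped the reaction, if anything has (D has run out first / forward and back rates have come level / all of E has reacted / it is still moving)
2. how much of the E has reacted by 8.0 h
3. how much Z there is at 8.0 h, in percent of the E charged
4. how much L there is at 8.0 h, in percent of the E charged
5. amount of Z if the flask were left three thousand times as long, in percent of the E charged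

- the earlier runs were read with a standard deviation of 0.5 percentage points
- the reaction counts as stopped when no species that holds the E changes by six tenths of a point or more over the second half of the time
- a reading of Z is of its free form alone

**Counting turnovers.** Suppose, as my own assumption, that E falls by a second-order step with D, one D per E. Then ln([D]/[E]) climbs in a straight line, and its slope is proportional to the excess of D over E. In epsilon the ratio began at 1.55 and, with E taken at the scatter, reached about 110, which is 4.26 e-foldings. Epsilon had an excess of 11.0 mM for 2.00 h; this flask has 2.00 mM for 8.0 h. Scaling by excess times time gives 3.10, the turnover count: the e-foldings of [D]/[E] that a flask's excess and time allow.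

This flask's count is smaller than epsilon's. Yet D still exceeds E in this flask, so I expected both to end the same way, with E gone first. The count leaves about 0.410% of the E, less than the scatter.

**The forecast.** It gave: all of E has reacted, with 100% reacted, Z at 2.6%, L at 60%, and Z at 2.6% after very long standing, judging that “1.1 equiv should just suffice”. My count allows a trace of E where the forecast has none, and it says nothing about Z or L.

**The result.** The flask gave: all of E has reacted, with 100% reacted, Z at 2.09%, L at 59.4%, and Z at 2.09% after very long standing.

    E + D → G (k = 0.208 M⁻¹ s⁻¹)
    G ⇌ Z (K = 0.866, k = 0.00343 s⁻¹)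
    E + G → X (k = 0.143 M⁻¹ s⁻¹)
    Z ⇌ L (K = 28.4, k = 0.00815 s⁻¹)

**Two flasks.** In this flask the half-life of E by the path from E + G to X was 0.25 h at 0.0425 h, short against 8.0 h. At 8.0 h E, the limiting reagent, stood at 0% and D at 25% of its own charge, the order that the positive count of 3.10 expected. With 34 mM of E the excess turns negative and the count becomes −18.6, which puts D out first, and that neighbour flask ended with D at 0% and E at 1.76%.

Readings and results stem from a simulated flask with made-up constants.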